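## The problem

Compound 26 is a cis-fused decalin of the eremophilane type. Locants used throughout: ring A = C1–C5 and C10, ring B = C5–C10, methyls C15 on C4 and C14 on C5, isopropenyl C11–C13 on C7, ketone at C8, angelates ((Z)-2-methylbut-2-enoates) on the C3 and C9 oxygens; β denotes the face that carries the two methyl groups. Six stereocentres must be set, (3R,4R,5R,7R,9R,10S); four are contiguous on ring A and include the quaternary C5, whose bonds to the tertiary carbons C4 and C10 are the most congested in the molecule. On ring A the two methyls are cis (β), the C3 oxygen, C6 and C9 all lie on the α face, and H10 is β, so the ring fusion is cis. C3, C4, C5 and C10 form one interlocked set that a single concerted event can fix. C9 sits next to C10 and can be brought in from the chiral pool to steer that event. C7 is epimerisable and equatorial in the all-equatorial chair of ring B, so it can be settled last but can direct nothing earlier. The angelates isomerise to tiglates under nucleophilic or basic acyl transfer and tolerate neither hydride, hydrogenation nor peracid; the C11=C12 alkene slips into conjugation with the C8 ketone under base; the α-oxy ketone at C9 can epimerise or undergo α-ketol shift. The esters therefore go on last and the isopropenyl group late. The enabling feature is that C15–C4–C5(C14)–C6 is the carbon set of (E)-2-methylbut-2-enal with its methyls cis, and that O3, C6 and C9 stand exactly where an endo [4+2] addition of that enal to an (E,E)-diene C3=C2–C1=C10 would place a C3 heteroatom surrogate, the formyl carbon and a C10 side chain.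

## Retrosynthesis

**Ester C–O bonds.** Cutting both angelate C–O bonds of 26 gives diol 24 and angelic acid 25. Any earlier esterification would expose the Z-enoates to hydride, peracid and palladium chemistry. The forward step must acylate two hindered secondary alcohols without Z to E isomerisation and without enolising the ketone.

**C9–O–Si, then C6–H and C7–H.** Diol 24 comes from silyl ether 23 by fluoride, and 23 from cross-conjugated dienone 22 by conjugate reduction. This places the C7 stereocentre at the very end, where the equatorial 7β arrangement is the thermodynamic one. It also leaves C6=C7 in place as the handle for the next cut. The reduction must spare the 1,1-disubstituted alkene.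

**C7–C11.** Dienone 22 is cut at the sp2–sp2 bond to α-iodoenone 20 and stannane 21; 20 comes from enone 19 by α-iodination. Attaching the isopropenyl group as a nucleophile to an sp3 C7 would need an aldol–dehydration of poor regiocontrol. The coupling must be neutral because C9–H is α' to the ketone.

**C3–O to C3–Si.** Alcohol 19 is traced to silane 18 by a stereoretentive Fleming–Tamao oxidation. Silicon travels unprotected through all earlier steps and is unmasked at the enone stage, the last point at which the molecule contains no electron-rich alkene. An oxygen at C3 from the outset would reverse the regiochemistry of the cycloaddition below.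

**C6=C7 (ring B).** Enone 18 opens by retro-aldol condensation (through aldol 17) to keto aldehyde 16, with a non-enolisable C6 aldehyde on C5 and a methyl ketone at C8. Compound 16 is reached from diol 15 by double oxidation. Diol 15 comes from alcohol 14 by hydrogenation with hydrogenolysis, and 14 from aldehyde 13 by reduction. The detour through the C6 alcohol is the price for avoiding a lactol between C6 and the C8 hydroxyl. Cutting C8–C9 or C9–C10 instead would discard the C9 stereocentre that the side chain delivers intact.

**C3–C4 and C5–C10 (key cut, ring A).** Cyclohexene 13 is divided into diene 11 and tiglic aldehyde 12. This is the most hindered pair of bonds, and the cut removes four stereocentres and the ring at once, leaving an acyclic diene with two stereocentres and an achiral commercial enal. Annulating ring A onto a preformed ring B would ask a β-methyl cyclohexenone to act as dienophile. The forward reaction must be regioselective (C10 to the formyl-bearing carbon), endo selective and face selective.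

**C1–C2.** Diene 11 is cut between the two alkenes into (E)-iodide 9 and vinylsilane 10 (Heck coupling); 9 comes from terminal alkyne 7 by hydrozirconation–iodination. Both alkene geometries follow from syn addition and syn elimination, and 10 is commercial.

**C9–C10.** Alkyne 7 is obtained from 6 and 5 by protecting-group steps, and 5 from aldehyde 3 and alkyne 4 by chelation-controlled addition. Aldehyde 3 comes from lactate 1 through ester 2. The lactate supplies C7, C8 and C9; its stereocentre (C8) sets C9 and is later oxidised away. The (R) series with a benzyl ether is chosen because chelation control then gives the required (9R) centre reliably and the benzyl group leaves during the later hydrogenation.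

## Roads not taken

**Alternative 1:** The cut is C5–C6, read backwards as a [3,3] shift that reconnects C3 to C8. Precursor A1 (3,3-dimethoxy-5,6-dimethyl-2-vinylbicyclo[2.2.2]oct-5-en-2-ol, vinyl on the side of the dimethyl alkene bridge) would be treated with KH and 18-crown-6. The anionic oxy-Cope rearrangement would give the cis-decalin enolate and then A2 (9,9-dimethoxy-11,12,13-trinor-cis-eremophil-3-en-8-one).
- Merits: the cis fusion and quaternary C5 arise in one strain-driven step that is probably more dependable than a hindered intermolecular cycloaddition; C8 and C9 emerge differentiated; C7 is the only enolisable position.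
- Weak points: A2 holds only two of the six stereocentres (C5, C10). C3 and C4 would have to come from a later hydroboration under substrate control. C9 arrives at the ketone oxidation level and must be reduced to 9β while C8 is a ketone. The isopropenyl group is absent. The bridged precursor offers no simple entry to one enantiomer.
- Comparison: this road is stronger on the reliability of its key step. The chosen plan sets four stereocentres and the absolute configuration in its key step and carries C9 in from the chiral pool.

**Alternative 2:** The cut is C4–C5 and C1–C10, ring A being annulated onto ring B. Enone A3 (trans-6-(tert-butyldimethylsilyloxy)-3-methyl-5-(prop-1-en-2-yl)cyclohex-2-en-1-one) and diene A4 ((Z)-3-(tert-butyldimethylsilyloxy)penta-1,3-diene) would combine under AlBr3/AlMe3 by Diels–Alder or double Michael addition. Acidic work-up would give A5 (8-(tert-butyldimethylsilyloxy)-cis-eremophil-11-ene-3,9-dione).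
- Merits: it is the most convergent option. C7 with its isopropenyl group and the C8 oxygen arrive from the chiral pool. After the annulation only two ketone reductions, esterification, desilylation and one oxidation would remain, a shorter endgame than the one chosen here.
- Weak points: the dienophile is a β-methyl cyclohexenone that must create quaternary C5. The strong Lewis acid needed threatens the isopropenyl group and the silyl enol ether. Face selection rests on remote C7. The oxygen pattern arrives transposed (C9 ketone, C8 ether), so C3 and C9 must each be reduced with the right sense. A3 itself needs a multi-step preparation.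
- Comparison: this road is better in step economy after the key step. The chosen plan offers a far more reactive, catalyst-controlled dienophile and the correct C8/C9 oxidation pattern from the start, at the cost of a longer linear sequence and late installation of C11–C13.

**Alternative 3:** The cut is C9–C10. The α-keto aldehyde A6 (4-[5-(tert-butyldimethylsilyloxy)-1,6-dimethylcyclohex-2-en-1-yl]-2-oxobutanal, ring stereotriad as in the target) would undergo a carbonyl-ene reaction with SnCl4 or heat. The C9 aldehyde would bond to C10 and the alkene would move to C1=C2, giving A7 (3-(tert-butyldimethylsilyloxy)-9-hydroxy-11,12,13-trinor-cis-eremophil-1-en-8-one).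
- Merits: ring B closes with the acyloin already in the correct oxidation pattern; C9 and C10 are set in an atom-economic step. As a ring B closure it is more direct than the reduction, oxidation and aldol sequence used here.
- Weak points: A6 presupposes the C3/C4/C5 triad, so the hardest part of the problem is untouched. α-Keto aldehydes hydrate and oligomerise. A 1,2-disubstituted alkene is a poor ene donor, and SnCl4 invites Prins-type capture and loss of the silyl ether. The 9β, cis-fused outcome is not assured. C7 must still be functionalised, now in competition with the acyloin side, and C1=C2 must be hydrogenated.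
- Comparison: this road closes ring B more directly. The chosen plan solves ring A and receives the C6 aldehyde directly from the cycloaddition; the resulting enone then provides the handle for C7.

Key step: step 8

Assumption: the (R)-configured oxazaborolidinium ion is taken to expose the Si face of the α-carbon of 12, by analogy with the formyl C–H···O binding model for 2-substituted enals; if the sense proves opposite, the (S) catalyst is used, both antipodes being available.

## Route

Step 1
Reactants: 1 methyl (R)-lactate
Product: 2 methyl (2R)-2-(benzyloxy)propanoate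
Conditions: BnOC(=NH)CCl3, TfOH (cat.), cyclohexane–CH2Cl2, rt
Reagents that add atoms: benzyl 2,2,2-trichloroacetimidate, ClC(Cl)(Cl)C(=N)OCc1ccccc1
Why: Acid-catalysed imidate O-benzylation runs under non-basic conditions, so the α-stereocentre of the lactate is not epimerised.

Step 2
Reactants: 2 methyl (2R)-2-(benzyloxy)propanoate
Product: 3 (2R)-2-(benzyloxy)propanal
Conditions: i-Bu2AlH, CH2Cl2, −78 °C; aq. KNaC4H4O6
Reagents that add atoms: none
Why: Partial ester reduction stops at the aluminium hemiacetal at low temperature and releases the configurationally labile α-alkoxy aldehyde only on work-up; it is used at once.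

Step 3
Reactants: 3 (2R)-2-(benzyloxy)propanal; 4 ethynyl(trimethyl)silane
Product: 5 (3R,4R)-4-(benzyloxy)-1-(trimethylsilyl)pent-1-yn-3-ol
Conditions: 4, n-BuLi, Et2O, −78 → 0 °C; ZnBr2, 0 °C; then 3, −78 → 0 °C; aq. NH4Cl
Reagents that add atoms: none
Why: Chelation-controlled addition of an alkynylzinc bromide to an α-benzyloxy aldehyde: zinc bridges the carbonyl and ether oxygens and the nucleophile enters anti to the methyl group, giving the syn (3R,4R) product and thereby C9 (R).

Step 4
Reactants: 5 (3R,4R)-4-(benzyloxy)-1-(trimethylsilyl)pent-1-yn-3-ol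
Product: 6 (3R,4R)-4-(benzyloxy)-3-(tert-butyldimethylsilyloxy)-1-(trimethylsilyl)pent-1-yne
Conditions: TBSCl, imidazole, DMF, rt
Reagents that add atoms: tert-butyldimethylsilyl chloride, CC(C)(C)[Si](C)(C)Cl
Why: Standard silylation of a secondary propargylic alcohol; a bulky, weakly basic silyl ether is chosen for O9 because it will sit next to the diene under Lewis acid catalysis and must come off last with fluoride.

Step 5
Reactants: 6 (3R,4R)-4-(benzyloxy)-3-(tert-butyldimethylsilyloxy)-1-(trimethylsilyl)pent-1-yne
Product: 7 (3R,4R)-4-(benzyloxy)-3-(tert-butyldimethylsilyloxy)pent-1-yne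
Conditions: K2CO3, MeOH, rt
Reagents that add atoms: none
Why: Methanolysis of the alkynyl C–Si bond by catalytic methoxide is selective over the O–Si bond of the hindered secondary silyl ether.

Step 6
Reactants: 7 (3R,4R)-4-(benzyloxy)-3-(tert-butyldimethylsilyloxy)pent-1-yne
Product: 9 (1E,3R,4R)-4-(benzyloxy)-3-(tert-butyldimethylsilyloxy)-1-iodopent-1-ene, via alkenylzirconocene chloride 8 (not isolated)
Conditions: Cp2Zr(H)Cl, THF, rt; then I2, 0 °C
Reagents that add atoms: iodine, II
Why: Hydrozirconation of a terminal alkyne is a syn addition that places zirconium on the terminal carbon; iodinolysis of the C–Zr bond proceeds with retention and gives the (E)-iodide.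

Step 7
Reactants: 9 (1E,3R,4R)-4-(benzyloxy)-3-(tert-butyldimethylsilyloxy)-1-iodopent-1-ene; 10 dimethyl(phenyl)(vinyl)silane
Product: 11 (1E,3E,5R,6R)-6-(benzyloxy)-5-(tert-butyldimethylsilyloxy)-1-[dimethyl(phenyl)silyl]hepta-1,3-diene
Conditions: Pd(OAc)2 (5 mol %), PPh3 (10 mol %), Ag2CO3 (1 equiv), MeCN, 50 °C
Reagents that add atoms: none
Why: Heck reaction: zerovalent palladium inserts into the C–I bond, the alkenyl group is delivered to the CH2 terminus of the vinylsilane and syn β-hydride elimination gives the (E)-alkene. The silver salt abstracts iodide and suppresses β-silyl elimination, so silicon is retained and the iodide geometry is kept.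

Step 8
Reactants: 11 (1E,3E,5R,6R)-6-(benzyloxy)-5-(tert-butyldimethylsilyloxy)-1-[dimethyl(phenyl)silyl]hepta-1,3-diene; 12 tiglic aldehyde
Product: 13 (1S,2S,5R,6R)-2-[(1R,2R)-2-(benzyloxy)-1-(tert-butyldimethylsilyloxy)propyl]-5-[dimethyl(phenyl)silyl]-1,6-dimethylcyclohex-3-ene-1-carbaldehyde
Conditions: 12 (3 equiv), (3aR)-1-(2-methylphenyl)-3,3-diphenyltetrahydro-1H,3H-pyrrolo[1,2-c][1,3,2]oxazaborole (C24H24BNO, 20 mol %), (CF3SO2)2NH (17 mol %), CH2Cl2, −78 → −20 °C
Reagents that add atoms: none
Why: The protonated oxazaborolidine binds the formyl oxygen of s-trans 12 and lowers its LUMO; the [4+2] cycloaddition with 11 is concerted but asynchronous, the β-carbon C4 bonding ahead to the silicon-bearing terminus C3 while C5–C10 lags. The closest known reaction type is the oxazaborolidinium- or aluminium-Lewis-acid-catalysed Diels–Alder reaction of 2-substituted enals such as tiglic aldehyde with (E)-1-substituted and 1-silyl dienes. Ring A is closed by intermolecular [4+2] cycloaddition, both ring bonds (C3–C4 and C5–C10) forming suprafacially on each partner. At C4 and C5 the cis methyls follow from the E geometry of 12. C3 and C10 are fixed relative to C5 by the endo position of the formyl group, which places silicon and the C9 chain (the two E substituents of the diene) cis to C6 and trans to the methyls. The absolute sense at C4 and C5 comes from the catalyst, which lets the diene reach only the Si face of the enal α-carbon; C10 relative to C9 comes from attack on the diene face anti to the silyloxy group in the rotamer with C9–H eclipsing the diene, the same face the catalyst demands (matched pair). The step needs regioselectivity (C10 to the formyl-bearing carbon), secured by the alkyl substituent at C10 and β-silicon stabilisation of the positive charge developing at C2, and endo selectivity, the usual outcome for Lewis-acid-bound enals with acyclic (E,E)-dienes; the bulky silyl ether at the dienylic position and the remote benzyl ether are chosen so that neither binds nor is ionised by the catalyst.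

Step 9
Reactants: 13 (1S,2S,5R,6R)-2-[(1R,2R)-2-(benzyloxy)-1-(tert-butyldimethylsilyloxy)propyl]-5-[dimethyl(phenyl)silyl]-1,6-dimethylcyclohex-3-ene-1-carbaldehyde
Product: 14 {2-[(1R,2R)-2-(benzyloxy)-1-(tert-butyldimethylsilyloxy)propyl]-5-[dimethyl(phenyl)silyl]-1,6-dimethylcyclohex-3-en-1-yl}methanol (ring configuration as in 13)
Conditions: NaBH4, MeOH, 0 °C
Reagents that add atoms: none
Why: Borohydride reduction of the non-enolisable aldehyde; taking C6 to the alcohol prevents lactol formation with the C8 hydroxyl once that is released and removes the group that would complicate the hydrogenation.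

Step 10
Reactants: 14 {2-[(1R,2R)-2-(benzyloxy)-1-(tert-butyldimethylsilyloxy)propyl]-5-[dimethyl(phenyl)silyl]-1,6-dimethylcyclohex-3-en-1-yl}methanol
Product: 15 (1R,2R)-1-(tert-butyldimethylsilyloxy)-1-{4-[dimethyl(phenyl)silyl]-2-(hydroxymethyl)-2,3-dimethylcyclohexyl}propan-2-ol (ring substituents placed as in 13)
Conditions: H2 (1 atm), 10% Pd/C, EtOAc–EtOH, rt
Reagents that add atoms: none
Why: Heterogeneous hydrogenation saturates the cis-disubstituted ring alkene and hydrogenolyses the benzyl ether in one operation; the silyl ether and the arylsilane are inert and no stereocentre is created.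

Step 11
Reactants: 15 (1R,2R)-1-(tert-butyldimethylsilyloxy)-1-{4-[dimethyl(phenyl)silyl]-2-(hydroxymethyl)-2,3-dimethylcyclohexyl}propan-2-ol
Product: 16 2-[(1R)-1-(tert-butyldimethylsilyloxy)-2-oxopropyl]-5-[dimethyl(phenyl)silyl]-1,6-dimethylcyclohexane-1-carbaldehyde (ring configuration as in 13)
Conditions: (COCl)2, DMSO, CH2Cl2, −78 °C; Et3N, −78 → 0 °C
Reagents that add atoms: none
Why: Swern oxidation converts both hydroxyls into alkoxysulfonium ions before base is added, so the 1,5-diol goes to the keto aldehyde without passing through a lactol; the C8 stereocentre is erased as planned.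

Step 12
Reactants: 16 2-[(1R)-1-(tert-butyldimethylsilyloxy)-2-oxopropyl]-5-[dimethyl(phenyl)silyl]-1,6-dimethylcyclohexane-1-carbaldehyde
Product: 18 3α-[dimethyl(phenyl)silyl]-9β-(tert-butyldimethylsilyloxy)-11,12,13-trinor-cis-eremophil-6-en-8-one, via β-hydroxy ketone 17 (not isolated)
Conditions: (PhCH2)2NH·CF3CO2H (0.5 equiv), benzene, 60 °C
Reagents that add atoms: none
Why: Intramolecular aldol condensation under ammonium carboxylate catalysis: only the methyl side of the ketone can reach the non-enolisable C6 aldehyde through a six-membered ring (attack from C9 would close a four-membered ring), and dehydration gives the ring B enone. The near-neutral buffer keeps C9 from epimerising.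

Step 13
Reactants: 18 3α-[dimethyl(phenyl)silyl]-9β-(tert-butyldimethylsilyloxy)-11,12,13-trinor-cis-eremophil-6-en-8-one
Product: 19 3α-hydroxy-9β-(tert-butyldimethylsilyloxy)-11,12,13-trinor-cis-eremophil-6-en-8-one
Conditions: Hg(OAc)2, AcOOH (32% in AcOH), AcOH, rt
Reagents that add atoms: peracetic acid, CC(=O)OO
Why: Fleming–Tamao oxidation: ipso-mercuration removes phenyl from silicon and the peracid-induced 1,2-shift of C3 from silicon to oxygen goes with retention, giving the 3α-alcohol. The electron-poor enone alkene and the silyl ether are not attacked by the electrophilic reagents.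

Step 14
Reactants: 19 3α-hydroxy-9β-(tert-butyldimethylsilyloxy)-11,12,13-trinor-cis-eremophil-6-en-8-one
Product: 20 3α-hydroxy-7-iodo-9β-(tert-butyldimethylsilyloxy)-11,12,13-trinor-cis-eremophil-6-en-8-one
Conditions: I2, pyridine–CH2Cl2 (1:1), 0 °C → rt
Reagents that add atoms: iodine, II
Why: α-Iodination of an enone by the pyridine addition, iodination and elimination sequence (Baylis–Hillman-type), known for 4,4-disubstituted cyclohexenones; the free secondary alcohol is tolerated.

Step 15
Reactants: 20 3α-hydroxy-7-iodo-9β-(tert-butyldimethylsilyloxy)-11,12,13-trinor-cis-eremophil-6-en-8-one; 21 tributyl(prop-1-en-2-yl)stannane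
Product: 22 3α-hydroxy-9β-(tert-butyldimethylsilyloxy)-cis-eremophila-6,11-dien-8-one
Conditions: 21 (1.5 equiv), Pd2(dba)3 (5 mol %), AsPh3 (20 mol %), CuI (10 mol %), NMP, rt
Reagents that add atoms: none
Why: Stille coupling of an α-iodoenone with zerovalent palladium under neutral, room-temperature conditions forms C7–C11 without base, so C9–H α' to the ketone is not exposed to epimerisation.

Step 16
Reactants: 22 3α-hydroxy-9β-(tert-butyldimethylsilyloxy)-cis-eremophila-6,11-dien-8-one
Product: 23 3α-hydroxy-9β-(tert-butyldimethylsilyloxy)-cis-eremophil-11-en-8-one (isopropenyl β at C7)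
Conditions: [(Ph3P)CuH]6 (0.5 equiv), H2O (5 equiv), degassed toluene, rt
Reagents that add atoms: none
Why: Conjugate reduction by phosphine-stabilised copper hydride: hydride adds to C6 of the enone, the unactivated 1,1-disubstituted alkene is not reduced, and water protonates the copper enolate at C7. Axial protonation is expected to give the 7β (equatorial) epimer, which is also the thermodynamically preferred one.

Step 17
Reactants: 23 3α-hydroxy-9β-(tert-butyldimethylsilyloxy)-cis-eremophil-11-en-8-one
Product: 24 3α,9β-dihydroxy-cis-eremophil-11-en-8-one (isopropenyl β at C7)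
Conditions: HF·pyridine, pyridine, THF, 0 °C → rt
Reagents that add atoms: none
Why: Fluoride-induced cleavage of the secondary silyl ether under buffered, mildly acidic conditions, which avoid base-induced migration of the C11 alkene into conjugation and α-ketol rearrangement.

Step 18
Reactants: 24 3α,9β-dihydroxy-cis-eremophil-11-en-8-one; 25 angelic acid
Product: 26 (3R,4R,5R,7R,9R,10S)-3α,9β-bis(angeloyloxy)-cis-eremophil-11-en-8-one
Conditions: 25 (4 equiv), 2,4,6-Cl3C6H2COCl (4 equiv), Et3N, toluene, rt; then 24, toluene, 75 °C
Reagents that add atoms: none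
Why: Yamaguchi esterification: the mixed anhydride of angelic acid acylates both secondary alcohols at its less hindered carbonyl without a nucleophilic catalyst, the protocol known to transfer the angeloyl group with retention of the Z geometry.

## Compound list

1 | methyl (R)-lactate | COC(=O)[C@@H](C)O | starting material
2 | methyl (2R)-2-(benzyloxy)propanoate | COC(=O)[C@@H](C)OCc1ccccc1 | intermediate
3 | (2R)-2-(benzyloxy)propanal | O=C[C@@H](C)OCc1ccccc1 | intermediate
4 | ethynyl(trimethyl)silane | C#C[Si](C)(C)C | starting material
5 | (3R,4R)-4-(benzyloxy)-1-(trimethylsilyl)pent-1-yn-3-ol | C[Si](C)(C)C#C[C@@H](O)[C@@H](C)OCc1ccccc1 | intermediate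
6 | (3R,4R)-4-(benzyloxy)-3-(tert-butyldimethylsilyloxy)-1-(trimethylsilyl)pent-1-yne | C[Si](C)(C)C#C[C@@H](O[Si](C)(C)C(C)(C)C)[C@@H](C)OCc1ccccc1 | intermediate
7 | (3R,4R)-4-(benzyloxy)-3-(tert-butyldimethylsilyloxy)pent-1-yne | C#C[C@@H](O[Si](C)(C)C(C)(C)C)[C@@H](C)OCc1ccccc1 | intermediate
8 | chlorobis(cyclopentadienyl)[(1E,3R,4R)-4-(benzyloxy)-3-(tert-butyldimethylsilyloxy)pent-1-en-1-yl]zirconium (not isolated) | Cl[Zr](C1C=CC=C1)(C2C=CC=C2)/C=C/[C@@H](O[Si](C)(C)C(C)(C)C)[C@@H](C)OCc3ccccc3 | intermediate
9 | (1E,3R,4R)-4-(benzyloxy)-3-(tert-butyldimethylsilyloxy)-1-iodopent-1-ene | I/C=C/[C@@H](O[Si](C)(C)C(C)(C)C)[C@@H](C)OCc1ccccc1 | intermediate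
10 | dimethyl(phenyl)(vinyl)silane | C=C[Si](C)(C)c1ccccc1 | starting material
11 | (1E,3E,5R,6R)-6-(benzyloxy)-5-(tert-butyldimethylsilyloxy)-1-[dimethyl(phenyl)silyl]hepta-1,3-diene | c1ccccc1[Si](C)(C)/C=C/C=C/[C@@H](O[Si](C)(C)C(C)(C)C)[C@@H](C)OCc2ccccc2 | intermediate
12 | tiglic aldehyde, (E)-2-methylbut-2-enal | C/C=C(\C)C=O | starting material
13 | (1S,2S,5R,6R)-2-[(1R,2R)-2-(benzyloxy)-1-(tert-butyldimethylsilyloxy)propyl]-5-[dimethyl(phenyl)silyl]-1,6-dimethylcyclohex-3-ene-1-carbaldehyde (formyl, side chain and silyl cis; both methyls on the other face) | O=C[C@@]1(C)[C@H](C=C[C@@H]([Si](C)(C)c2ccccc2)[C@@H]1C)[C@@H](O[Si](C)(C)C(C)(C)C)[C@@H](C)OCc3ccccc3 | intermediate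
14 | {2-[(1R,2R)-2-(benzyloxy)-1-(tert-butyldimethylsilyloxy)propyl]-5-[dimethyl(phenyl)silyl]-1,6-dimethylcyclohex-3-en-1-yl}methanol, ring configuration as in 13 | OC[C@@]1(C)[C@H](C=C[C@@H]([Si](C)(C)c2ccccc2)[C@@H]1C)[C@@H](O[Si](C)(C)C(C)(C)C)[C@@H](C)OCc3ccccc3 | intermediate
15 | (1R,2R)-1-(tert-butyldimethylsilyloxy)-1-{4-[dimethyl(phenyl)silyl]-2-(hydroxymethyl)-2,3-dimethylcyclohexyl}propan-2-ol, ring substituents placed as in 13 | OC[C@@]1(C)[C@H](CC[C@@H]([Si](C)(C)c2ccccc2)[C@@H]1C)[C@@H](O[Si](C)(C)C(C)(C)C)[C@@H](C)O | intermediate
16 | 2-[(1R)-1-(tert-butyldimethylsilyloxy)-2-oxopropyl]-5-[dimethyl(phenyl)silyl]-1,6-dimethylcyclohexane-1-carbaldehyde, ring configuration as in 13 | O=C[C@@]1(C)[C@H](CC[C@@H]([Si](C)(C)c2ccccc2)[C@@H]1C)[C@@H](O[Si](C)(C)C(C)(C)C)C(C)=O | intermediate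
17 | 6-hydroxy-3α-[dimethyl(phenyl)silyl]-9β-(tert-butyldimethylsilyloxy)-11,12,13-trinor-cis-eremophilan-8-one, either C6 epimer (not isolated) | O=C1CC(O)[C@@]2(C)[C@H](CC[C@@H]([Si](C)(C)c3ccccc3)[C@@H]2C)[C@H]1O[Si](C)(C)C(C)(C)C | intermediate
18 | 3α-[dimethyl(phenyl)silyl]-9β-(tert-butyldimethylsilyloxy)-11,12,13-trinor-cis-eremophil-6-en-8-one | C1=C[C@@]2(C)[C@H](CC[C@@H]([Si](C)(C)c3ccccc3)[C@@H]2C)[C@@H](O[Si](C)(C)C(C)(C)C)C1=O | intermediate
19 | 3α-hydroxy-9β-(tert-butyldimethylsilyloxy)-11,12,13-trinor-cis-eremophil-6-en-8-one | C1=C[C@@]2(C)[C@H](CC[C@@H](O)[C@@H]2C)[C@@H](O[Si](C)(C)C(C)(C)C)C1=O | intermediate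
20 | 3α-hydroxy-7-iodo-9β-(tert-butyldimethylsilyloxy)-11,12,13-trinor-cis-eremophil-6-en-8-one | IC1=C[C@@]2(C)[C@H](CC[C@@H](O)[C@@H]2C)[C@@H](O[Si](C)(C)C(C)(C)C)C1=O | intermediate
21 | tributyl(prop-1-en-2-yl)stannane | C=C(C)[Sn](CCCC)(CCCC)CCCC | starting material
22 | 3α-hydroxy-9β-(tert-butyldimethylsilyloxy)-cis-eremophila-6,11-dien-8-one | C=C(C)C1=C[C@@]2(C)[C@H](CC[C@@H](O)[C@@H]2C)[C@@H](O[Si](C)(C)C(C)(C)C)C1=O | intermediate
23 | 3α-hydroxy-9β-(tert-butyldimethylsilyloxy)-cis-eremophil-11-en-8-one, isopropenyl β at C7 | C=C(C)[C@H]1C[C@@]2(C)[C@H](CC[C@@H](O)[C@@H]2C)[C@@H](O[Si](C)(C)C(C)(C)C)C1=O | intermediate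
24 | 3α,9β-dihydroxy-cis-eremophil-11-en-8-one, isopropenyl β at C7 | C=C(C)[C@H]1C[C@@]2(C)[C@H](CC[C@@H](O)[C@@H]2C)[C@@H](O)C1=O | intermediate
25 | angelic acid, (Z)-2-methylbut-2-enoic acid | C/C=C(/C)C(=O)O | starting material
26 | (3R,4R,5R,7R,9R,10S)-3α,9β-bis(angeloyloxy)-cis-eremophil-11-en-8-one (CNP0174755.1) | C=C(C)[C@H]1C[C@@]2(C)[C@H](CC[C@@H](OC(=O)/C(C)=C\C)[C@@H]2C)[C@@H](OC(=O)/C(C)=C\C)C1=O | target

## Step count and least certain steps

Total step count: 18. Longest linear sequence: 18 steps (1 to 26); compounds 4, 10, 12, 21 and 25 enter as purchased reagents.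

**Step 8 (key step).** The most likely failure is a rate too low at the congested C5–C10 bond at temperatures where the catalyst is selective. Forcing would erode the endo preference (the α-methyl competes with formyl for the endo position) and could ionise the dienylic C9–O bond or protodesilylate the dienylsilane. The fallback sets out from 11 and 12 and raises the electrophilicity of the dienophile by changing its nature. Aldehyde 12 is acetalised with ethylene glycol to 2-[(E)-but-2-en-2-yl]-1,3-dioxolane F1. F1 and 11 are combined with catalytic TMSOTf in CH2Cl2 at −78 °C in a cationic Diels–Alder reaction through the O-alkylated enal cation, giving the ethylene acetal of the adduct F2. Face selection then rests on the C9 silyloxy group alone. Hydrolysis with PPTS in wet acetone returns to the route at 13.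

**Step 16.** The most likely failures are slow hydride delivery to the neopentyl C6 with competing 1,2-reduction or dimerisation of the dienone, protonation of the enolate from the wrong face, and drift of the C11 alkene into conjugation on work-up. The fallback sets out from 22 and separates reduction from protonation. 1,4-Hydrosilylation with Et3SiH and RhCl(PPh3)3 (which also silylates O3) gives 3α,8-bis(triethylsilyloxy)-9β-(tert-butyldimethylsilyloxy)-cis-eremophila-7,11-diene F3. HF·pyridine then cleaves all three silyl groups and protonates C7 at the α-carbon of the dienol under acidic, kinetic conditions, rejoining the route at 24. If both C7 epimers form, brief treatment with a mild amine base should move the mixture toward the equatorial 7β isomer.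

**Step 18.** The most likely failures are Z to E isomerisation of the activated angeloyl unit by reversible conjugate addition of chloride or amine, incomplete acylation of the hindered C9 hydroxyl beside the ketone, and enolisation toward C7 or C9 at 75 °C with Et3N. The fallback sets out from 24 and 25 and exchanges the basic acyl-transfer manifold for an acidic one. Acid 25 is dehydrated with dicyclohexylcarbodiimide to angelic anhydride F4, which acylates 24 under Sc(OTf)3 catalysis in MeCN–CH2Cl2 at −20 °C, returning to the route at 26.

**Step 7.** The most likely failures are β-silyl elimination after insertion (loss of silicon to a terminal diene), insertion with the opposite regiochemistry, and E/Z erosion by readdition of palladium hydride. The fallback sets out from 9 and replaces the Heck reaction by a Suzuki–Miyaura coupling. Ethynyl(dimethyl)phenylsilane is hydroborated with pinacolborane (cat. Cp2Zr(H)Cl) to (E)-dimethyl(phenyl)[2-(4,4,5,5-tetramethyl-1,3,2-dioxaborolan-2-yl)ethenyl]silane F5, which is coupled with 9 (Pd(PPh3)4, aq. K3PO4, THF), returning to the route at 11.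

**Step 10.** The most likely failure is palladium-mediated migration of the C1=C2 bond toward C3 or C10 before saturation, which would scramble one of those centres, or incomplete debenzylation. The fallback sets out from 14 and separates the two events. Diimide reduction (2-nitrobenzenesulfonyl hydrazide, Et3N, CH2Cl2) gives {2-[(1R,2R)-2-(benzyloxy)-1-(tert-butyldimethylsilyloxy)propyl]-5-[dimethyl(phenyl)silyl]-1,6-dimethylcyclohexyl}methanol F6 without a metal hydride. Hydrogenolysis (H2, Pd(OH)2/C, EtOAc) then returns to the route at 15.

Further compounds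

F1 | step 8 | 2-[(E)-but-2-en-2-yl]-1,3-dioxolane | C/C=C(\C)C1OCCO1
F2 | step 8 | 2-{2-[(1R,2R)-2-(benzyloxy)-1-(tert-butyldimethylsilyloxy)propyl]-5-[dimethyl(phenyl)silyl]-1,6-dimethylcyclohex-3-en-1-yl}-1,3-dioxolane, ring configuration as in 13 | O1CCOC1[C@@]2(C)[C@H](C=C[C@@H]([Si](C)(C)c3ccccc3)[C@@H]2C)[C@@H](O[Si](C)(C)C(C)(C)C)[C@@H](C)OCc4ccccc4
F3 | step 16 | 3α,8-bis(triethylsilyloxy)-9β-(tert-butyldimethylsilyloxy)-cis-eremophila-7,11-diene | C=C(C)C1=C(O[Si](CC)(CC)CC)[C@H](O[Si](C)(C)C(C)(C)C)[C@H]2CC[C@@H](O[Si](CC)(CC)CC)[C@H](C)[C@@]2(C)C1
F4 | step 18 | angelic anhydride, (Z)-2-methylbut-2-enoic anhydride | C/C=C(/C)C(=O)OC(=O)/C(C)=C\C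
F5 | step 7 | (E)-dimethyl(phenyl)[2-(4,4,5,5-tetramethyl-1,3,2-dioxaborolan-2-yl)ethenyl]silane | C[Si](C)(/C=C/B1OC(C)(C)C(C)(C)O1)c1ccccc1
F6 | step 10 | {2-[(1R,2R)-2-(benzyloxy)-1-(tert-butyldimethylsilyloxy)propyl]-5-[dimethyl(phenyl)silyl]-1,6-dimethylcyclohexyl}methanol, ring configuration as in 15 | OC[C@@]1(C)[C@H](CC[C@@H]([Si](C)(C)c2ccccc2)[C@@H]1C)[C@@H](O[Si](C)(C)C(C)(C)C)[C@@H](C)OCc3ccccc3
A1 | alternative 1 | 3,3-dimethoxy-5,6-dimethyl-2-vinylbicyclo[2.2.2]oct-5-en-2-ol, vinyl syn to the alkene bridge | C=C[C@]1(O)C(OC)(OC)[C@H]2CC[C@@H]1C(C)=C2C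
A2 | alternative 1 | 9,9-dimethoxy-11,12,13-trinor-cis-eremophil-3-en-8-one | O=C1CC[C@@]2(C)[C@H](CCC=C2C)C1(OC)OC
A3 | alternative 2 | trans-6-(tert-butyldimethylsilyloxy)-3-methyl-5-(prop-1-en-2-yl)cyclohex-2-en-1-one | C=C(C)[C@H]1CC(C)=CC(=O)[C@@H]1O[Si](C)(C)C(C)(C)C
A4 | alternative 2 | (Z)-3-(tert-butyldimethylsilyloxy)penta-1,3-diene | C/C=C(\O[Si](C)(C)C(C)(C)C)C=C
A5 | alternative 2 | 8-(tert-butyldimethylsilyloxy)-cis-eremophil-11-ene-3,9-dione | C=C(C)[C@H]1C[C@@]2(C)[C@H](CCC(=O)[C@@H]2C)C(=O)[C@@H]1O[Si](C)(C)C(C)(C)C
A6 | alternative 3 | 4-[5-(tert-butyldimethylsilyloxy)-1,6-dimethylcyclohex-2-en-1-yl]-2-oxobutanal, ring stereotriad as in the target | O=CC(=O)CC[C@@]1(C)C=CC[C@@H](O[Si](C)(C)C(C)(C)C)[C@@H]1C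
A7 | alternative 3 | 3-(tert-butyldimethylsilyloxy)-9-hydroxy-11,12,13-trinor-cis-eremophil-1-en-8-one | O=C1CC[C@@]2(C)[C@H](C=C[C@@H](O[Si](C)(C)C(C)(C)C)[C@@H]2C)[C@H]1O
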